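**Retrosynthetic overview**

1. Target 17 comes from a Baeyer–Villiger ring expansion of bicyclo[3.2.1]octenedione 16: oxygen is inserted between the C8 ketone and the methoxy-bearing bridgehead C5. The step is run as a catalytic kinetic resolution, which fixes the absolute configuration.
2. Racemic 16 comes from hydrobenzofuranone 15 by an acid-induced benzyl shift from oxygen to carbon; 15 comes from an oxidative dearomatising annulation of phenol 14 with (Z)-alkene 6.
3. Alkene 6 comes from 4-chlorophenol: dibromination, Cu-catalysed methoxylation with in-pot O-methylation, then Suzuki coupling with (Z)-propenylboronic acid.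
4. Phenol 14 comes from hydroquinone: methylation, ortho-lithiation/borylation/oxidation, para-bromination, allyl Suzuki coupling.
5. Ring order: both benzene rings are bought; the tetrahydrofuran ring forms first (15), then the cyclopentane ring that closes the bicyclo[3.2.1]octane (16), then the lactone by ring expansion (17).

Assumption: racemic compounds 15 and 16 are drawn as the enantiomer that goes on to the target, and locants C1–C8 in the reasons are those of bicyclooctenedione 16.

**Route**

Step 1
Reactants: 1 4-chlorophenol
Product: 2 2,6-dibromo-4-chlorophenol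
Conditions: Br2 (2.1 equiv), AcOH, 20 °C
Reagents that add atoms: bromine BrBr
Why: Electrophilic aromatic bromination of a para-blocked phenol goes to both ortho positions; no stereocentre is formed.

Step 2
Reactants: 2 2,6-dibromo-4-chlorophenol
Product: 4 5-chloro-1,2,3-trimethoxybenzene, via sodium 4-chloro-2,6-dimethoxyphenolate 3 (not isolated)
Conditions: NaOMe (6 equiv), CuI (0.2 equiv), DMF/MeOH, 110 °C; then MeI (5 equiv), 25 °C
Reagents that add atoms: sodium methoxide C[O-].[Na+]; iodomethane CI
Why: Ullmann-type Cu-catalysed methoxylation replaces the two aryl bromides but leaves the much less reactive aryl chloride, and the resulting phenolate is O-methylated in the same pot (Williamson ether synthesis).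

Step 3
Reactants: 4 5-chloro-1,2,3-trimethoxybenzene; 5 (Z)-prop-1-en-1-ylboronic acid
Product: 6 (Z)-1,2,3-trimethoxy-5-(prop-1-en-1-yl)benzene
Conditions: Pd(OAc)2 (2 mol%), SPhos (4 mol%), K3PO4, toluene/H2O, 80 °C
Reagents that add atoms: none
Why: Suzuki–Miyaura coupling with a bulky biaryl phosphine activates the electron-rich aryl chloride, and transmetalation and reductive elimination retain the Z geometry of the alkenylboron partner.

Step 4
Reactants: 7 hydroquinone
Product: 8 1,4-dimethoxybenzene
Conditions: MeI (2.5 equiv), K2CO3, acetone, reflux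
Reagents that add atoms: iodomethane CI
Why: Double Williamson O-methylation of a simple diphenol.

Step 5
Reactants: 8 1,4-dimethoxybenzene
Product: 11 2,5-dimethoxyphenol, via aryllithium 9 (not isolated), via dimethyl arylboronate 10 (not isolated)
Conditions: n-BuLi, TMEDA, Et2O, 0 to 25 °C; B(OMe)3, −78 to 25 °C; then AcOH, 30% H2O2, 0 °C
Reagents that add atoms: hydrogen peroxide OO
Why: Directed ortho-metalation next to a methoxy group, borylation, and oxidative conversion of the C–B bond into C–O (aryl shift from boron to oxygen) give the phenol at the only type of ring position available.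

Step 6
Reactants: 11 2,5-dimethoxyphenol
Product: 12 4-bromo-2,5-dimethoxyphenol
Conditions: NBS (1.0 equiv), MeCN, −20 to 0 °C
Reagents that add atoms: N-bromosuccinimide O=C1CCC(=O)N1Br
Why: Electrophilic bromination goes para to the free hydroxyl, the most activated and least hindered position (the other ortho site is flanked by two oxygen substituents).

Step 7
Reactants: 12 4-bromo-2,5-dimethoxyphenol; 13 potassium allyltrifluoroborate
Product: 14 4-allyl-2,5-dimethoxyphenol
Conditions: Pd(OAc)2 (3 mol%), RuPhos (6 mol%), K2CO3, toluene/H2O 10:1, 80 °C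
Reagents that add atoms: none
Why: Suzuki–Miyaura coupling of an aryl bromide with an allyltrifluoroborate tolerates the free phenol, and the unsubstituted allyl group raises no α/γ question.

Step 8
Reactants: 14 4-allyl-2,5-dimethoxyphenol; 6 (Z)-1,2,3-trimethoxy-5-(prop-1-en-1-yl)benzene
Product: 16 rac-(1R,5R,6R,7R)-3-allyl-5-methoxy-6-methyl-7-(3,4,5-trimethoxyphenyl)bicyclo[3.2.1]oct-3-ene-2,8-dione, via hydrobenzofuranone 15 (not isolated)
Conditions: 6 (1.5 equiv), PhI(OAc)2 (1.1 equiv, slow addition), HFIP/CH2Cl2 1:4, −40 °C; then TfOH (0.1 equiv), −40 to 0 °C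
Reagents that add atoms: none
Why: Oxidative dearomatisation of 14 gives a 2,5-dimethoxyphenoxonium ion whose oxocarbenium carbon (C5, bearing OMe) is attacked by the β-carbon of 6 in the π-stacked orientation (aryl over the carbonyl edge, methyl of the Z-alkene over C4, which sets methyl trans to OMe at C5/C6), carbonyl-oxygen capture of the benzylic cation with loss of the remote O-methyl to acetate gives hydrobenzofuranone 15, and acid re-ionisation of its benzylic C–O bond lets the vinylogous-ester carbon C1 close on the cation anti to the methyl (aryl exo, methyl endo) — a stepwise cationic (5+2) annulation of the phenol oxidative-dearomatisation type finished by the hydrobenzofuranone-to-bicyclo[3.2.1]octanoid rearrangement, giving racemic 16.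

Step 9
Reactants: 16 rac-(1R,5R,6R,7R)-3-allyl-5-methoxy-6-methyl-7-(3,4,5-trimethoxyphenyl)bicyclo[3.2.1]oct-3-ene-2,8-dione
Product: 17 (1R,5S,8R,9R)-3-allyl-5-methoxy-9-methyl-8-(3,4,5-trimethoxyphenyl)-6-oxabicyclo[3.2.2]non-3-ene-2,7-dione
Conditions: Sc(OTf)3 (5 mol%), chiral N,N'-dioxide ligand (propane-1,3-diyl-bridged bis[pipecolic acid 2,6-diisopropylanilide] N,N'-dioxide, 6 mol%, enantiomer giving (1R,5S,8R,9R)-17), m-CPBA (0.55 equiv), EtOAc, −20 °C, stopped near 50% conversion; chromatography, one recrystallisation
Reagents that add atoms: 3-chloroperoxybenzoic acid O=C(OO)c1cccc(Cl)c1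
Why: Proposed new method: the chiral Sc(OTf)3–N,N'-dioxide complex binds the bridging C8 ketone together with the neighbouring bridgehead OMe as a five-membered chelate, so peracid addition to C8 (from the face over the enone bridge, away from the exo aryl) and Criegee collapse take place inside the chiral pocket and only the (1R,5R,6R,7R) enantiomer of 16 is oxidised at a useful rate (kinetic resolution, which fixes the absolute configuration of all four stereocentres, the unreacted antipode being removed by chromatography), while the α-methoxy carbon C5 (lone-pair-stabilised, a far better migrating group than the acyl-bearing C1) shifts from carbon to oxygen with retention and expands the one-carbon bridge into the ketal-lactone; the closest known reaction type is the Sc(OTf)3/chiral N,N'-dioxide Baeyer–Villiger oxidation used for desymmetrisation and kinetic resolution of monocyclic cyclohexanones and cyclobutanones, not yet shown for bridged α-alkoxy 1,3-diketones.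

**Compound list**

1 | 4-chlorophenol | Oc1ccc(Cl)cc1 | starting material
2 | 2,6-dibromo-4-chlorophenol | Oc1c(Br)cc(Cl)cc1Br | intermediate
3 | sodium 4-chloro-2,6-dimethoxyphenolate (not isolated) | [Na+].[O-]c1c(OC)cc(Cl)cc1OC | intermediate
4 | 5-chloro-1,2,3-trimethoxybenzene | COc1cc(Cl)cc(OC)c1OC | intermediate
5 | (Z)-prop-1-en-1-ylboronic acid | C/C=C\B(O)O | starting material
6 | (Z)-1,2,3-trimethoxy-5-(prop-1-en-1-yl)benzene | C/C=C\c1cc(OC)c(OC)c(OC)c1 | intermediate
7 | hydroquinone (benzene-1,4-diol) | Oc1ccc(O)cc1 | starting material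
8 | 1,4-dimethoxybenzene | COc1ccc(OC)cc1 | intermediate
9 | (2,5-dimethoxyphenyl)lithium (not isolated) | [Li]c1cc(OC)ccc1OC | intermediate
10 | dimethyl (2,5-dimethoxyphenyl)boronate (not isolated) | COB(OC)c1cc(OC)ccc1OC | intermediate
11 | 2,5-dimethoxyphenol | COc1ccc(OC)c(O)c1 | intermediate
12 | 4-bromo-2,5-dimethoxyphenol | COc1cc(Br)c(OC)cc1O | intermediate
13 | potassium allyltrifluoroborate | C=CC[B-](F)(F)F.[K+] | starting material
14 | 4-allyl-2,5-dimethoxyphenol | C=CCc1cc(OC)c(O)cc1OC | intermediate
15 | rac-(2R,3R,3aS)-5-allyl-3a-methoxy-3-methyl-2-(3,4,5-trimethoxyphenyl)-3,3a-dihydro-1-benzofuran-6(2H)-one (not isolated; 2-aryl and 3-methyl cis, 3-methyl trans to 3a-OMe) | C=CCC1=C[C@]2(OC)[C@H](C)[C@H](c3cc(OC)c(OC)c(OC)c3)OC2=CC1=O | intermediate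
16 | rac-(1R,5R,6R,7R)-3-allyl-5-methoxy-6-methyl-7-(3,4,5-trimethoxyphenyl)bicyclo[3.2.1]oct-3-ene-2,8-dione (aryl exo, methyl endo) | C=CCC1=C[C@@]2(OC)C(=O)[C@@H](C1=O)[C@H](c1cc(OC)c(OC)c(OC)c1)[C@H]2C | intermediate
17 | (1R,5S,8R,9R)-3-allyl-5-methoxy-9-methyl-8-(3,4,5-trimethoxyphenyl)-6-oxabicyclo[3.2.2]non-3-ene-2,7-dione | C=CCC1=C[C@@]2(OC)OC(=O)[C@@H](C1=O)[C@H](c1cc(OC)c(OC)c(OC)c1)[C@H]2C | target

**Step count and risks**

Total steps: 9. Longest linear sequence: 6 (steps 4, 5, 6, 7, 8, 9); the alkene branch (steps 1–3) joins at step 8.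

The three steps most likely to fail:

Step 8 is the least secure. The alkene can attack the phenoxonium ion at the allyl-bearing para carbon or at the free ortho carbon instead of C5. The ion can lose an allylic proton to give a quinone methide. The iodane can oxidise 6. The stacking model that places the methyl endo is an extrapolation; the (E)-alkene would give the 6-epimeric series by the same approach, which is why the (Z)-alkene is used. The fallback sets out from 14 and returns at 16. Phenol 14 is oxidised alone with PhI(OAc)2 in MeOH at 0 °C, where methanol capture is faster than any side reaction, to give the quinone monoketal 4-allyl-3,6,6-trimethoxycyclohexa-2,4-dien-1-one F1. F1 is ionised with TMSOTf (10 mol%) in CH2Cl2 at −78 °C in the presence of 6 (Lewis-acid quinone-ketal/propenylbenzene condensation, no oxidant present). Hydrobenzofuranone 15 is now isolated and freed of regio- and stereoisomers by chromatography. Pure 15 is then rearranged with BF3·OEt2 or catalytic TfOH in CH2Cl2 at 0 °C to 16.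

Step 9 is the proposed new step. The selectivity factor on this substrate is unknown, and the correct ligand antipode has to be found with one screening pair. The Lewis acid may ionise the ketal-lactone product, and excess peracid could epoxidise the allyl group. The fallback uses known chemistry, sets out from 16 and returns at 17. Racemic 16 is separated by preparative chiral SFC (amylose tris(3,5-dimethylphenylcarbamate) phase, CO2/MeOH) into (1R,5R,6R,7R)-3-allyl-5-methoxy-6-methyl-7-(3,4,5-trimethoxyphenyl)bicyclo[3.2.1]oct-3-ene-2,8-dione F2 and its (1S,5S,6S,7S) antipode F3. F2 is then oxidised with m-CPBA/NaHCO3 in CH2Cl2 at 0 °C. In this substrate-controlled Baeyer–Villiger oxidation the α-methoxy carbon migrates, giving 17.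

Step 3 can suffer from slow oxidative addition to the electron-rich aryl chloride, protodeboronation of 5, or partial Z to E isomerisation; any E-alkene would feed the wrong diastereomer series into step 8. The fallback sets out from 4 and returns at 6. Chloride 4 is coupled with propyne (PdCl2(MeCN)2, XPhos, Cs2CO3, MeCN, 90 °C, sealed tube; copper-free Sonogashira coupling) to give 1,2,3-trimethoxy-5-(prop-1-yn-1-yl)benzene F4. F4 is then semihydrogenated (H2, Pd/CaCO3 poisoned with Pb(OAc)2, quinoline, EtOAc, 20 °C); syn addition of hydrogen gives the Z-alkene 6.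

**Further compounds**

F1 | step 8 | 4-allyl-3,6,6-trimethoxycyclohexa-2,4-dien-1-one | C=CCC1=CC(OC)(OC)C(=O)C=C1OC
F2 | step 9 | (1R,5R,6R,7R)-3-allyl-5-methoxy-6-methyl-7-(3,4,5-trimethoxyphenyl)bicyclo[3.2.1]oct-3-ene-2,8-dione | C=CCC1=C[C@@]2(OC)C(=O)[C@@H](C1=O)[C@H](c1cc(OC)c(OC)c(OC)c1)[C@H]2C
F3 | step 9 | (1S,5S,6S,7S)-3-allyl-5-methoxy-6-methyl-7-(3,4,5-trimethoxyphenyl)bicyclo[3.2.1]oct-3-ene-2,8-dione | C=CCC1=C[C@]2(OC)C(=O)[C@H](C1=O)[C@@H](c1cc(OC)c(OC)c(OC)c1)[C@@H]2C
F4 | step 3 | 1,2,3-trimethoxy-5-(prop-1-yn-1-yl)benzene | CC#Cc1cc(OC)c(OC)c(OC)c1
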